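The decalin is disconnected at C4a–C5, so that ring B is closed onto a dearomatised ring A. Ring A is carried as a 2-alkyl-3-methylphenol; enantioselective ortho-hydroxylation at C8a converts it into an ortho-quinol whose dienone (C1 carbonyl, C2=C3 and C4=C4a alkenes, C8a carbinol) has its electrophilic δ-carbon at the methyl-bearing C4a, within reach of C5 of the ethyl ketone tethered to C8a. A single amine-mediated vinylogous Michael addition then forms C4a–C5, closes ring B and sets the C4a quaternary centre and C5 from the C8a stereocentre. Its precursor is (R)-6-hydroxy-5-methyl-6-(3-oxopentyl)cyclohexa-2,4-dien-1-one.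

Key step: step 4

Remark on numbering: decalin positions are C1 (angelate carbon), C2 (ketone), C3 (acetyl-bearing), C4, C4a (methyl-bearing), C5 (methyl-bearing), C6 (acetate carbon), C7, C8, C8a (carbinol). Ring A is C1–C4, C4a, C8a; ring B is C4a, C5–C8, C8a. The target is (1S,4aR,5R,6S,8aR): on ring B the C8a hydroxyl, both methyls and the C6 acetate are all cis; the C1 ester oxygen is trans to the C8a hydroxyl.

Assumption: the sense of induction of the chiral iodyl reagent on phenol 4 is not known in advance. The reagent from tert-leucinol is used as whichever enantiomer (R)-5 requires.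

Remark on the amine in step 4: a primary amine is chosen instead of a secondary amine such as pyrrolidine. In the chair-like closure the enamine substituent syn to nitrogen ends up equatorial at C5, and only that arrangement gives the C5 methyl cis to the C4a methyl.

Step 1
Reactants: 1 2-hydroxy-6-methylbenzaldehyde; 2 1-(triphenylphosphoranylidene)butan-2-one
Product: 3 (E)-1-(2-hydroxy-6-methylphenyl)pent-1-en-3-one
Conditions: toluene, 100 °C
Reagents that add atoms: none
Why: Wittig olefination with a ketone-stabilised ylide tolerates the free phenol and should give the (E)-enone, whose geometry is erased in the next step.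

Step 2
Reactants: 3 (E)-1-(2-hydroxy-6-methylphenyl)pent-1-en-3-one
Product: 4 1-(2-hydroxy-6-methylphenyl)pentan-3-one
Conditions: H2 (1 atm), 5% Pd/C, EtOAc, rt
Reagents that add atoms: none
Why: Catalytic hydrogenation saturates the conjugated alkene much faster than it touches the ketone or the arene.

Step 3
Reactants: 4 1-(2-hydroxy-6-methylphenyl)pentan-3-one
Product: 5 (R)-6-hydroxy-5-methyl-6-(3-oxopentyl)cyclohexa-2,4-dien-1-one
Conditions: 4-tert-butyl-2-(2-iodylphenyl)-4,5-dihydro-1,3-oxazole (1.3 equiv, the enantiomer that gives (R)-5), CH2Cl2, −25 to 0 °C; cold filtration, solution used at once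
Reagents that add atoms: 4-tert-butyl-2-(2-iodylphenyl)-4,5-dihydro-1,3-oxazole (hand not drawn), CC(C)(C)C1COC(=N1)c1ccccc1I(=O)=O
Why: Hydroxylative phenol dearomatisation with a pentavalent iodine reagent: the phenol oxygen binds iodine and an iodyl oxygen is passed intramolecularly to the alkyl-bearing, more electron-rich ortho carbon C8a, the oxazoline stereocentre choosing the face that gives the (R)-carbinol, while the methyl next to the new sp3 carbon should slow [4+2] dimerisation.

Step 4
Reactants: 5 (R)-6-hydroxy-5-methyl-6-(3-oxopentyl)cyclohexa-2,4-dien-1-one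
Product: 8 (4aR,5R,8aR)-8a-hydroxy-4a,5-dimethyl-4,4a,5,7,8,8a-hexahydronaphthalene-1,6-dione, via side-chain (Z)-enamine 6 (not isolated), via bicyclic N-cyclohexyl imine 7 (not isolated)
Conditions: cyclohexylamine (0.3 equiv), PhCO2H (0.3 equiv), CH2Cl2, −20 °C to rt; aq. NH4Cl
Reagents that add atoms: none
Why: Proposed new method: the primary amine condenses with the unhindered side-chain ketone and the derived secondary enamine 6 adds through C5 to C4a, the δ-carbon of the C1 dienone (vinylogous Michael addition); tautomerisation of the dienolate to the conjugated C2–C3 enone and hydrolysis of imine 7 release 8 and the amine. The closest known reaction type is the amine-catalysed intramolecular Michael addition of tethered ketones and aldehydes to cyclohexa-2,5-dienones, extended here to the 1,6-position of a cyclohexa-2,4-dienone in line with intermolecular enamine 1,6-additions to dienones. Ring B closes in the 6-exo-trig mode through a chair in which the C4a methyl is axial and anti to C1. C4a is controlled by the C8a stereocentre, since the three-atom tether can bring C5 only to the face of the dienone that carries C8, which makes the fusion cis and the methyl cis to the hydroxyl; C5 is controlled by enamine geometry, the (Z)-enamine favoured with a primary amine placing the C5 methyl equatorial and exo, cis to the C4a methyl, whereas an (E)-enamine would have to carry it axially over ring A. The step needs C5 and not C7 as the donor and C4a and not C1 or C3 as the acceptor: C5 cannot reach C3, its aldol addition to C1 is reversible, the C7 enamine can reach C3 only through a boat leading to a strained, non-conjugated bicyclo[2.2.2]octenone, and the 1,6-adduct alone keeps an enone, so it is the expected outlet; C5, flanked by the new quaternary centre, should not epimerise under these mild conditions.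

Step 5
Reactants: 8 (4aR,5R,8aR)-8a-hydroxy-4a,5-dimethyl-4,4a,5,7,8,8a-hexahydronaphthalene-1,6-dione
Product: 9 (4aR,5R,6S,8aR)-6,8a-dihydroxy-4a,5-dimethyl-4a,5,6,7,8,8a-hexahydronaphthalen-1(4H)-one
Conditions: LiAlH(OtBu)3 (2.5 equiv), THF, −78 to −30 °C
Reagents that add atoms: none
Why: Chemoselective hydride reduction: the saturated C6 ketone should react faster than the conjugated, neopentyl C1 carbonyl, and with the C4a methyl axial on ring B (the conformer favoured once the C8a oxygen carries aluminium) hydride enters equatorially, opposite that methyl, giving the axial 6-alcohol cis to both methyls.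

Step 6
Reactants: 9 (4aR,5R,6S,8aR)-6,8a-dihydroxy-4a,5-dimethyl-4a,5,6,7,8,8a-hexahydronaphthalen-1(4H)-one
Product: 10 (4aR,5R,6S,8aR)-6-acetoxy-8a-hydroxy-4a,5-dimethyl-4a,5,6,7,8,8a-hexahydronaphthalen-1(4H)-one
Conditions: Ac2O, DMAP (0.1 equiv), pyridine, rt
Reagents that add atoms: acetic anhydride, CC(=O)OC(C)=O
Why: Nucleophile-catalysed acylation of the only secondary hydroxyl; the ring-fusion tertiary hydroxyl is too hindered to react.

Step 7
Reactants: 10 (4aR,5R,6S,8aR)-6-acetoxy-8a-hydroxy-4a,5-dimethyl-4a,5,6,7,8,8a-hexahydronaphthalen-1(4H)-one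
Product: 11 (1R,4aR,5R,6S,8aR)-6-acetoxy-4a,5-dimethyl-1,4,4a,5,6,7,8,8a-octahydronaphthalene-1,8a-diol (C1 hydroxyl trans to C8a hydroxyl)
Conditions: Me4NBH(OAc)3 (4 equiv), AcOH/MeCN 1:1, −30 to 0 °C
Reagents that add atoms: none
Why: Hydroxyl-directed triacetoxyborohydride reduction (Evans–Saksena type): the borohydride bound to the C8a oxygen delivers hydride to C1 on the face of the C8a–O bond, so the new hydroxyl is trans to it, and the reagent leaves the ester and the alkene alone.

Step 8
Reactants: 11 (1R,4aR,5R,6S,8aR)-6-acetoxy-4a,5-dimethyl-1,4,4a,5,6,7,8,8a-octahydronaphthalene-1,8a-diol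
Product: 12 2,3-epoxide of 11 with the oxirane on the face of the C1 hydroxyl
Conditions: mCPBA (1.3 equiv), NaHCO3, CH2Cl2, 0 °C
Reagents that add atoms: 3-chloroperoxybenzoic acid, O=C(OO)c1cccc(Cl)c1
Why: Hydroxyl-directed peracid epoxidation (Henbest): the allylic C1 hydroxyl hydrogen-bonds the peracid and delivers oxygen to its own face; these two stereocentres are erased later and only serve to steer the ring opening.

Step 9
Reactants: 12 2,3-epoxide of 11
Product: 15 (1R,2R,4aR,5R,6S,8aR)-6-acetoxy-4a,5-dimethyl-1,2,4a,5,6,7,8,8a-octahydronaphthalene-1,2,8a-triol (C1 and C2 hydroxyls cis; C3=C4 alkene), via hydroxy selenide 13 (not isolated), via selenoxide 14 (not isolated)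
Conditions: PhSeSePh (0.7 equiv), NaBH4 (1.4 equiv), EtOH, rt; then THF, 30% H2O2, 0 °C to rt
Reagents that add atoms: none
Why: Epoxide-to-allylic-alcohol transposition: phenylselenide opens the oxirane anti at C3 (the carbon remote from the C1 carbinol, which deactivates C2 inductively and sterically), and the selenoxide undergoes syn-elimination away from the hydroxyl towards C4, leaving the C2 alcohol allylic.

Step 10
Reactants: 15 (1R,2R,4aR,5R,6S,8aR)-6-acetoxy-4a,5-dimethyl-1,2,4a,5,6,7,8,8a-octahydronaphthalene-1,2,8a-triol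
Product: 16 (1S,4aR,5R,6S,8aR)-6-acetoxy-1,8a-dihydroxy-4a,5-dimethyl-4a,5,6,7,8,8a-hexahydronaphthalen-2(1H)-one
Conditions: activated MnO2 (15 equiv), CH2Cl2, rt
Reagents that add atoms: none
Why: Chemoselective allylic oxidation: MnO2 oxidises the allylic C2 alcohol and leaves the saturated C1 and tertiary C8a hydroxyls, under neutral conditions that should not epimerise C1.

Step 11
Reactants: 16 (1S,4aR,5R,6S,8aR)-6-acetoxy-1,8a-dihydroxy-4a,5-dimethyl-4a,5,6,7,8,8a-hexahydronaphthalen-2(1H)-one
Product: 17 (1S,4aR,5R,6S,8aR)-6-acetoxy-8a-hydroxy-4a,5-dimethyl-2-oxo-1,2,4a,5,6,7,8,8a-octahydronaphthalen-1-yl (Z)-2-methylbut-2-enoate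
Conditions: angelic acid (3 equiv), 2,4,6-trichlorobenzoyl chloride (3 equiv), Et3N (3 equiv), toluene, rt; then 16, 75 °C
Reagents that add atoms: angelic acid, C/C=C(/C)C(=O)O
Why: Yamaguchi esterification of the single secondary alcohol through the preformed mixed anhydride, run without DMAP so that the (Z)-alkene is not isomerised to the tiglate.

Step 12
Reactants: 17 the C1 angelate
Product: 18 3-iodo derivative of 17 (iodine on C3 of the C2 enone)
Conditions: I2 (2 equiv), pyridine/CH2Cl2 1:1, rt, dark
Reagents that add atoms: iodine, II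
Why: Pyridine-promoted α-iodination of a cyclic enone (conjugate addition of pyridine, iodination of the enolate, elimination), which works on cyclohexenones with a quaternary γ-carbon; exclusion of light protects the angelate geometry.

Step 13
Reactants: 18 3-iodo enone
Product: 20 CNP0196241.1 (1S,4aR,5R,6S,8aR)-6-acetoxy-3-acetyl-8a-hydroxy-4a,5-dimethyl-2-oxo-1,2,4a,5,6,7,8,8a-octahydronaphthalen-1-yl (Z)-2-methylbut-2-enoate, via 1-ethoxyvinyl enone 19 (not isolated)
Conditions: tributyl(1-ethoxyvinyl)stannane (1.5 equiv), PdCl2(PPh3)2 (5 mol%), CuI (10 mol%), DMF, 60 °C; then 1 M HCl, THF, rt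
Reagents that add atoms: tributyl(1-ethoxyvinyl)stannane, C=C(OCC)[Sn](CCCC)(CCCC)CCCC; water, O
Why: Stille coupling of an α-iodoenone with an acetyl-anion equivalent, then mild hydrolysis of the enol ether to the methyl ketone; both esters and the tertiary alcohol should survive dilute acid at rt.

Compound list
1 | 2-hydroxy-6-methylbenzaldehyde | Cc1cccc(O)c1C=O | starting material
2 | 1-(triphenylphosphoranylidene)butan-2-one | CCC(=O)C=P(c1ccccc1)(c1ccccc1)c1ccccc1 | starting material
3 | (E)-1-(2-hydroxy-6-methylphenyl)pent-1-en-3-one | CCC(=O)/C=C/c1c(C)cccc1O | intermediate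
4 | 1-(2-hydroxy-6-methylphenyl)pentan-3-one | CCC(=O)CCc1c(C)cccc1O | intermediate
5 | (R)-6-hydroxy-5-methyl-6-(3-oxopentyl)cyclohexa-2,4-dien-1-one (key-step precursor) | CCC(=O)CC[C@]1(O)C(=O)C=CC=C1C | intermediate
6 | (Z)-N-cyclohexyl enamine of the side-chain ketone of 5 (C5=C6, methyl syn to N) | C/C=C(\NC1CCCCC1)CC[C@]1(O)C(=O)C=CC=C1C | intermediate (not isolated)
7 | N-cyclohexyl C6 imine of 8 | O=C1C=CC[C@]2(C)[C@@H](C)C(=NC3CCCCC3)CC[C@]12O | intermediate (not isolated)
8 | (4aR,5R,8aR)-8a-hydroxy-4a,5-dimethyl-4,4a,5,7,8,8a-hexahydronaphthalene-1,6-dione (key-step product) | O=C1C=CC[C@]2(C)[C@@H](C)C(=O)CC[C@]12O | intermediate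
9 | (4aR,5R,6S,8aR)-6,8a-dihydroxy-4a,5-dimethyl-4a,5,6,7,8,8a-hexahydronaphthalen-1(4H)-one | O=C1C=CC[C@]2(C)[C@@H](C)[C@@H](O)CC[C@]12O | intermediate
10 | (4aR,5R,6S,8aR)-6-acetoxy-8a-hydroxy-4a,5-dimethyl-4a,5,6,7,8,8a-hexahydronaphthalen-1(4H)-one | O=C1C=CC[C@]2(C)[C@@H](C)[C@@H](OC(C)=O)CC[C@]12O | intermediate
11 | (1R,4aR,5R,6S,8aR)-6-acetoxy-4a,5-dimethyl-1,4,4a,5,6,7,8,8a-octahydronaphthalene-1,8a-diol | O[C@@H]1C=CC[C@]2(C)[C@@H](C)[C@@H](OC(C)=O)CC[C@]12O | intermediate
12 | 2,3-epoxide of 11, oxirane cis to the C1 hydroxyl | O[C@@H]1[C@@H]2O[C@@H]2C[C@]3(C)[C@@H](C)[C@@H](OC(C)=O)CC[C@]13O | intermediate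
13 | 3-phenylselanyl-1,2,8a-triol 6-acetate (selenium trans to the C2 hydroxyl, cis to the C8a hydroxyl) | O[C@@H]1[C@H](O)[C@@H]([Se]c2ccccc2)C[C@]3(C)[C@@H](C)[C@@H](OC(C)=O)CC[C@]13O | intermediate (not isolated)
14 | selenoxide of 13 | O[C@@H]1[C@H](O)[C@@H]([Se](=O)c2ccccc2)C[C@]3(C)[C@@H](C)[C@@H](OC(C)=O)CC[C@]13O | intermediate (not isolated)
15 | (1R,2R,4aR,5R,6S,8aR)-6-acetoxy-4a,5-dimethyl-1,2,4a,5,6,7,8,8a-octahydronaphthalene-1,2,8a-triol | O[C@@H]1[C@H](O)C=C[C@]2(C)[C@@H](C)[C@@H](OC(C)=O)CC[C@]12O | intermediate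
16 | (1S,4aR,5R,6S,8aR)-6-acetoxy-1,8a-dihydroxy-4a,5-dimethyl-4a,5,6,7,8,8a-hexahydronaphthalen-2(1H)-one | O[C@@H]1C(=O)C=C[C@]2(C)[C@@H](C)[C@@H](OC(C)=O)CC[C@]12O | intermediate
17 | C1 angelate of 16 | C/C=C(/C)C(=O)O[C@@H]1C(=O)C=C[C@]2(C)[C@@H](C)[C@@H](OC(C)=O)CC[C@]12O | intermediate
18 | 3-iodo derivative of 17 | C/C=C(/C)C(=O)O[C@@H]1C(=O)C(I)=C[C@]2(C)[C@@H](C)[C@@H](OC(C)=O)CC[C@]12O | intermediate
19 | 3-(1-ethoxyvinyl) derivative of 17 | C/C=C(/C)C(=O)O[C@@H]1C(=O)C(C(=C)OCC)=C[C@]2(C)[C@@H](C)[C@@H](OC(C)=O)CC[C@]12O | intermediate (not isolated)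
20 | CNP0196241.1 | C/C=C(/C)C(=O)O[C@@H]1C(=O)C(C(C)=O)=C[C@]2(C)[C@@H](C)[C@@H](OC(C)=O)CC[C@]12O | target

Total step count: 13. Longest linear sequence: 13 steps (1 to 20).

Steps most likely to fail

1. Step 4 (proposed new method). Several processes could outrun the wanted closure: the C7 enamine adding to C3 to give a bridged bicyclo[2.2.2]octenone, amine conjugate addition to the dienone, [4+2] dimerisation of the quinol, or closure with the C5 methyl on the wrong face. The fallback uses a doubly stabilised donor in which only C5 can be the nucleophile. It sets out from 1 and comes back at 8. Wittig olefination of 1 with methyl 3-oxo-4-(triphenylphosphoranylidene)butanoate should give methyl (E)-5-(2-hydroxy-6-methylphenyl)-3-oxopent-4-enoate F1. Hydrogenation (H2, Pd/C) gives methyl 5-(2-hydroxy-6-methylphenyl)-3-oxopentanoate F2. The hydroxylative dearomatisation of step 3 gives methyl 5-[(1R)-1-hydroxy-2-methyl-6-oxocyclohexa-2,4-dien-1-yl]-3-oxopentanoate F3. Base-mediated Michael addition of the β-keto ester (Cs2CO3, MeCN, 0 °C), the classical soft donor for 1,6-addition to dienones, closes ring B to the 5-methoxycarbonyl analogue of 8 that lacks the C5 methyl, F4. C-methylation (MeI, K2CO3, acetone) gives the 5-methyl-5-methoxycarbonyl compound F5. Krapcho dealkoxycarbonylation (LiCl, wet DMSO, 130 °C) then gives 8, with C5 set by protonation of the enol on the face opposite the axial C4a methyl.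

2. Step 3. Oxygen may be delivered to the unsubstituted ortho carbon (ortho-quinone formation), the reagent may discriminate the two faces of C8a poorly, or the quinol may dimerise before use. The fallback replaces iodine-based oxygen transfer by copper–dioxygen chemistry and makes no new compound (F0). It sets out from 4 and comes back at 5: the lithium phenolate of 4 (LiOH or n-BuLi) is oxidised with O2 in the presence of [Cu(MeCN)4]PF6 and sparteine in THF at −78 °C, conditions known to hydroxylate the alkylated ortho carbon of 2-alkylphenolates enantioselectively; the sparteine antipode is chosen for the (R)-quinol.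

3. Step 5. The hydride may also attack the C1 enone carbonyl (loss of chemoselectivity), giving mixtures of mono- and bis-reduced material. The fallback gives up selective reduction in favour of exhaustive reduction and selective re-oxidation. It sets out from 8 and comes back at 9: excess i-Bu2AlH (CH2Cl2, −78 °C) reduces both carbonyls in the 1,2-sense to (4aR,5R,6S,8aR)-4a,5-dimethyl-1,4,4a,5,6,7,8,8a-octahydronaphthalene-1,6,8a-triol F6 (C1 epimers), and MnO2 in CH2Cl2 re-oxidises only the allylic C1 alcohol to give 9.

Further compounds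
F1 | step 4 | methyl (E)-5-(2-hydroxy-6-methylphenyl)-3-oxopent-4-enoate | COC(=O)CC(=O)/C=C/c1c(C)cccc1O
F2 | step 4 | methyl 5-(2-hydroxy-6-methylphenyl)-3-oxopentanoate | COC(=O)CC(=O)CCc1c(C)cccc1O
F3 | step 4 | methyl 5-[(1R)-1-hydroxy-2-methyl-6-oxocyclohexa-2,4-dien-1-yl]-3-oxopentanoate | COC(=O)CC(=O)CC[C@]1(O)C(=O)C=CC=C1C
F4 | step 4 | 5-methoxycarbonyl analogue of 8 lacking the C5 methyl (C5 epimers or enol) | O=C1C=CC[C@]2(C)C(C(=O)OC)C(=O)CC[C@]12O
F5 | step 4 | 5-methyl-5-methoxycarbonyl analogue of 8 (C5 epimers) | O=C1C=CC[C@]2(C)C(C)(C(=O)OC)C(=O)CC[C@]12O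
F0 | step 3 | none | none
F6 | step 5 | (4aR,5R,6S,8aR)-4a,5-dimethyl-1,4,4a,5,6,7,8,8a-octahydronaphthalene-1,6,8a-triol (C1 epimers) | OC1C=CC[C@]2(C)[C@@H](C)[C@@H](O)CC[C@]12O
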